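The constants belong to no real substance, and the outcome is calculated.

- Each stirred, constant-volume vessel gets the same charges, and the flasks differ in what, if anything, is fed slowly, so we ask whether the order of addition moves the target.

| flask | starting material | reagent | protic impurity | time | remark |
|---|---|---|---|---|---|
| alder | 2.0 mM | 1.20 mM | 0.600 mM | 80 s | everything together at the start |
| cedar | 2.0 mM | 1.20 mM (fed, over 15 s) | 0.600 mM | 80 s | all else is in the flask from the start; the feed brings no volume worth counting |
| birch | 2.0 mM (fed, over 15 s) | 1.20 mM | 0.600 mM | 80 s | all else is in the flask from the start; the feed brings no volume worth counting |

    starting material + protic impurity → quenched substrate (k1 = 37 L mol⁻¹ s⁻¹)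
    starting material + reagent + target → 2 target (k2 = 7.2 × 10⁵ L² mol⁻² s⁻¹)
    reagent → decomposition product (k3 = 1.6 × 10⁻⁵ s⁻¹)
    starting material + reagent → target (k4 = 0.096 L mol⁻¹ s⁻¹)

1. which flask leads in amount of target, in percent of the starting material charged ("all alike" within 1.5 percentage points) (alder / cedar / birch / all alike)
2. how much target is there at the end, in percent of the starting material charged: alder
3. how much target is there at the end, in percent of the starting material charged: cedar
4. how much target is there at the end, in percent of the starting material charged: birch

- The bench rule is to find the limiting reagent and count: each target formed by the two target-forming steps costs one reagent and one starting material, so with reagent limiting the yield Y is the reagent charge over the starting material charge, 60.0%.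

- That rule stops holding by itself where the quench can take starting material below the reagent charge. Taking the whole impurity charge from the starting material leaves 1.40 mM, and dividing by the reagent charge gives 1.17, which we call the cover C, the starting material surviving the worst quench per reagent charged. With C above one, and time to finish, the quench cannot lower Y in this scheme; below one, the race between quench and target enters.

- Time must still be checked. Reagent's half-life by decomposition is 720 min, far longer than the 80 s run. In alder, the uncatalysed step acts as a seed of 1.33 × 10⁻⁴ mM, the constant of that step over the constant of the catalysed step. Target must climb 3.95 powers of ten, each costing 1.33 s with charges held, so takeoff comes near 5.26 s, well inside the run. The feeds in cedar and birch end at 15 s, also inside it. We therefore commit to 60.0% in each flask.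

- The forecast gives 60% for alder, 60% for cedar and 60% for birch, hence all alike, holding that “Reagent is therefore limiting in every flask”; it puts takeoff in alder near 6 s, and we put it near 5.26 s.

- The simulation gives 60.0% for alder, 60.0% for cedar and 60.0% for birch, hence all alike.



- In cedar, the quench reached the midpoint of its turnover up to 80 s at 7.87 s, and the catalysed step reached its own at 14.2 s, while reagent was still being fed. By 40.0 s, cedar's reagent stood at 0% of its charge and target at 60.0%, while the quench went on, leaving 16.4% of the impurity at 80.0 s. With cover 1.17, the count held. A cedar flask charged with 3.4 mM of starting material has cover 2.33 and yield 35.3% by the count; it ended at 35.3% target, with 47.1% of its starting material left.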